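- The G left over after the lag falls nearly exponentially, so we freeze the living ends and read a pseudo-first-order constant k′, the slope of −ln G against time, which is proportional to their concentration.

| flask | G | Z | remark | time |
|---|---|---|---|---|
| grey | 2.1 M | 0.25 mol% | run made earlier |  |
| violet | 2.1 M | 0.38 mol% | run made earlier |  |
| flask | 2.1 M | 0.5 mol% |  | 15 h |

- grey (time / h: D / %, G / %): 0.667: 2, 102; 2.00: 13, 89; 3.00: 22, 83; 5.00: 48, 49; 8.00: 78, 22; 10.0: 89, 10; 12.0: 93, 6
- violet (time / h: D / %, G / %): 1.00: 2, 95; 1.33: 3, 92; 2.00: 13, 89; 3.00: 29, 70; 5.00: 61, 43; 8.00: 88, 12; 12.0: 100, 2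

(each reading ± 2 percentage points)

- average number of monomer units in a chain (chains begun, living or dead) at 15 h
- part of the G that has reacted at 15 h

- the average divides the monomer in chains by the number of chains begun, living and dead together
- the earlier runs do not show the number of chains; that part of a forecast is a guess

- Time: by hand, each extra hour multiplies the leftover G by exp(−k′). The grey run reads 0.318 h⁻¹ from 5.00 h to 10.0 h, and the violet run 0.425 h⁻¹ from 5.00 h to 8.00 h.
- Z: by hand, a fixed yield of ends per Z gives the same violet-to-grey ratio in k′ as in Z, 1.52, but the k′ ratio read from the runs is 1.34, less than that. We carry the reading 0.696 as n, the reaction order of k′ in Z, the logarithm of the k′ ratio over that of the Z ratio.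
- Our reckoning for the flask: k′ is 0.515 h⁻¹. With the grey run's lag of 2.76 h, conversion reaches 99.8 %.
- Chains are not shown, so we fix no dp. With n below one, we lean above the 200 that one chain per Z gives.
- The forecast says dp 190 (130 to 270) and c 99.5 % (97.5 % to 100 %), on the ground that “one chain per Z gives dp of about 200”.

    G + X → D + X, rate k1*[X]*[G] (k = 1.53 M⁻¹ min⁻¹)
    G + E → X + D (k = 0.00565 M⁻¹ min⁻¹)
    2 E → J (k = 1.54 M⁻¹ min⁻¹)
    Z ⇌ E (K = 9.00, k = 0.00597 min⁻¹)

- The flask gives dp 419 and c 99.6 %. At 15.0 h it holds X at 0.00500 M, about half of the 0.0105 M of Z charged. Taking this dp to the grey run, n makes the flask's chains 1.62 times the grey run's. With the grey run's conversion of 93.3 % at 12.0 h, that reckons dp 636, and the grey run stands at 575.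

Readings and results stem from a simulated flask for an exercise; noise was put on by code.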